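**Retrosynthetic overview**

1. Locants used throughout: ring C1 (O-angelate), C2, C3 (its methyl = C15), C4 (OAc), C5, C6; side chain C7 (CH3), C8, C9 (OAc), C10=C11. Endgame: angelate by acylation of the C1 alcohol, C1 carbinol by reduction of a C1 ketone, C9 acetate by Mitsunobu inversion of a (9S)-alcohol.
2. The C1 ketone and the C9 hydroxyl come from hydrolysis of a temporary dihydropyran ring (enol ether O–C1=C2 whose oxygen is the C9 oxygen). The C3 methyl and the C4 oxygen come from a temporary C15–O–Si–C4 oxasilolane (Tamao–Fleming oxidation, then C15–OH to CH3).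
3. Key disconnection: the carbocycle is made by a silicon-tethered intramolecular Diels–Alder reaction of a (Z)-dienyl vinylsilyl ether, which forms C5–C6 and C3–C4 and sets C3, C4 and C6 in one operation.
4. Enabling feature: on the ring C1–C6 the C3 methyl carbon (C15) and the C4 oxygen are cis-vicinal, so C15 and C4 can be tied through O–Si into a five-membered ring. The C1 oxygen lies 1,5 to the C9 oxygen across C6–C7–C8, so one oxygen can serve both in a six-membered cyclic enol ether, whose C7 methyl (pseudoaxial when C9 is S) then steers the π-face.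
5. Ring order: δ-lactone/pyran ring first (from methyl hydrogen (R)-3-methylglutarate, enone, CBS reduction); then cyclohexene and oxasilolane together in the key step; then both temporary rings are opened.

Key step: step 8

Remark: the ester C/C=C(/C)C(=O)O is read as the (Z)-2-methylbut-2-enoate (angelate); stannane 9 is treated as not purchasable and is made in step 5.

**Route**

Step 1
Reactants: 1 (3R)-5-methoxy-3-methyl-5-oxopentanoic acid (methyl hydrogen (R)-3-methylglutarate); 2 (2-methylprop-1-en-1-yl)magnesium bromide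
Product: 4 methyl (3R)-3,7-dimethyl-5-oxooct-6-enoate, via acid chloride 3 (not isolated)
Conditions: (COCl)2, DMF (cat.), CH2Cl2, 0 °C to rt, evaporate; then 2 (1.05 equiv), CuI (10 mol %), THF, −78 to −40 °C
Reagents that add atoms: none
Why: Copper-catalysed acylation of the alkenyl Grignard reagent by the acid chloride (used at once, so that no chloride/methoxy scrambling through a cyclic acyloxonium ion erodes the future C7) is far faster than attack on the methyl ester or on the β,β-disubstituted enone formed, so the reaction should stop at ketone 4.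

Step 2
Reactants: 4 methyl (3R)-3,7-dimethyl-5-oxooct-6-enoate
Product: 5 methyl (3R,5S)-5-hydroxy-3,7-dimethyloct-6-enoate
Conditions: (R)-Me-CBS (0.2 equiv), catecholborane (1.5 equiv), PhMe, −78 °C; MeOH, then aq. NaHCO3
Reagents that add atoms: none
Why: Corey–Bakshi–Shibata reduction in which the 2-methylpropenyl group acts as the large substituent, so the (R)-catalyst should give the (5S)-carbinol (the future C9, deliberately opposite to the target), the ester and the trisubstituted alkene being inert to catecholborane at −78 °C.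

Step 3
Reactants: 5 methyl (3R,5S)-5-hydroxy-3,7-dimethyloct-6-enoate
Product: 6 (4R,6S)-4-methyl-6-(2-methylprop-1-en-1-yl)oxan-2-one (trans lactone)
Conditions: PPTS (5 mol %), PhMe, 4 Å MS, 60 °C
Reagents that add atoms: none
Why: Acid-catalysed intramolecular transesterification (lactonisation) of the δ-hydroxy ester, driven by removal of methanol on the sieves; no stereocentre is touched and the trans lactone can be separated from any cis isomer left by step 2.

Step 4
Reactants: 6 (4R,6S)-4-methyl-6-(2-methylprop-1-en-1-yl)oxan-2-one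
Product: 7 (2S,4R)-4-methyl-2-(2-methylprop-1-en-1-yl)-3,4-dihydro-2H-pyran-6-yl diphenyl phosphate
Conditions: KHMDS, (PhO)2P(O)Cl, HMPA, THF, −78 °C
Reagents that add atoms: diphenyl chlorophosphate, O=P(Cl)(Oc1ccccc1)Oc1ccccc1
Why: Kinetic enolisation of the lactone at its only α-CH2 and O-phosphorylation of the enolate gives the ketene acetal phosphate (enol phosphate formation), the cross-coupling handle at the future C1.

Step 5
Reactants: 8 prop-2-yn-1-ol
Product: 9 (2Z)-3-(tributylstannyl)prop-2-en-1-ol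
Conditions: LiAlH4, THF, 0 °C to rt; then Bu3SnOTf, −78 °C to rt
Reagents that add atoms: tributyltin trifluoromethanesulfonate, CCCC[Sn](CCCC)(CCCC)OS(=O)(=O)C(F)(F)F
Why: Hydroxyl-directed trans-hydroalumination of the propargylic alcohol gives a cyclic (Z)-vinylalanate whose Al–C bond is exchanged for tin with retention, so the stannyl group should end cis to CH2OH.

Step 6
Reactants: 7 (2S,4R)-4-methyl-2-(2-methylprop-1-en-1-yl)-3,4-dihydro-2H-pyran-6-yl diphenyl phosphate; 9 (2Z)-3-(tributylstannyl)prop-2-en-1-ol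
Product: 10 (2Z)-3-[(2S,4R)-4-methyl-2-(2-methylprop-1-en-1-yl)-3,4-dihydro-2H-pyran-6-yl]prop-2-en-1-ol
Conditions: Pd(PPh3)4 (5 mol %), LiCl (3 equiv), THF, 60 °C; Et3N-buffered work-up and silica
Reagents that add atoms: none
Why: Stille coupling of a lactone-derived ketene acetal phosphate with an alkenylstannane, which should proceed with retention of the (Z)-geometry and tolerate the free hydroxyl; the buffered work-up prevents acid-induced spiroketalisation of the 2-alkoxydiene.

Step 7
Reactants: 10 (2Z)-3-[(2S,4R)-4-methyl-2-(2-methylprop-1-en-1-yl)-3,4-dihydro-2H-pyran-6-yl]prop-2-en-1-ol; 11 chloro(ethenyl)dimethylsilane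
Product: 12 ethenyl(dimethyl){[(2Z)-3-[(2S,4R)-4-methyl-2-(2-methylprop-1-en-1-yl)-3,4-dihydro-2H-pyran-6-yl]prop-2-en-1-yl]oxy}silane
Conditions: Et3N, DMAP (cat.), CH2Cl2, 0 °C; filtration through basic alumina, used crude
Reagents that add atoms: none
Why: Silylation of the primary allylic alcohol with a chlorosilane and amine base puts the vinylsilane dienophile on a three-atom C–O–Si tether (temporary silicon connection) under basic conditions that keep the acid-labile 2-alkoxydiene intact.

Step 8
Reactants: 12 ethenyl(dimethyl){[(2Z)-3-[(2S,4R)-4-methyl-2-(2-methylprop-1-en-1-yl)-3,4-dihydro-2H-pyran-6-yl]prop-2-en-1-yl]oxy}silane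
Product: 13 silicon-tethered cycloadduct: (2S,4R,4aS,6R,7R)-4-methyl-2-(2-methylprop-1-en-1-yl)-3,4,4a,5,6,7-hexahydro-2H-chromene whose C6 (target C4) carries Si(CH3)2 and whose C7 (target C3) carries CH2O, Si and O being joined in a cis-fused 2,2-dimethyl-1,2-oxasilolane; enol ether C8=C8a
Conditions: PhMe (0.01 M), BHT (0.1 equiv), N,O-bis(trimethylsilyl)acetamide (0.2 equiv), base-washed sealed tube, 160 °C
Reagents that add atoms: none
Why: Thermal type-1 intramolecular Diels–Alder reaction of a vinylsilane held to the diene by a temporary Si–O tether (silicon-tethered IMDA), concerted and suprafacial on both partners, the cyclic 2-alkoxydiene raising the diene HOMO. Two rings close at once: the cyclohexene C1–C6 by [4+2] cycloaddition (bonds C5–C6 and C3–C4) and the 1-oxa-2-silacyclopentane (C3, C15, O, Si, C4) in the fused mode, which the three-atom tether enforces and which fixes the regiochemistry (silicon-bearing C4 to C3, CH2 to C6). Because the tether leaves C3 from the inside (Z) position, only the cis-fused transition state is within reach, so C15 and Si come out cis on C3/C4; with C15 inside and C7 outside (C7 is locked cis to the ring oxygen in the dihydropyran), C15 and C7 end up trans on C3 and C6. The absolute sense comes from the dihydropyran half-chair, in which the equatorial isobutenyl group at (9S)-C9 forces the C7 methyl pseudoaxial, so that the dienophile adds to C6 anti to that methyl through a chair-like axial-attack geometry. The step needs cycloaddition below the temperature at which [1,5]-hydrogen shift of the (Z)-dienyl ether or Claisen ring expansion of the product's allyl vinyl ether sets in, which the electron-rich diene, high dilution, BHT and an acid scavenger should secure.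

Step 9
Reactants: 13 silicon-tethered cycloadduct
Product: 14 (2S,4R,4aS,6R,7R)-7-(hydroxymethyl)-4-methyl-2-(2-methylprop-1-en-1-yl)-3,4,4a,5,6,7-hexahydro-2H-chromen-6-ol
Conditions: KF, KHCO3, 30% H2O2, THF–MeOH (1:1), 40 °C
Reagents that add atoms: hydrogen peroxide, OO
Why: Tamao–Fleming oxidation of the alkoxydimethylsilyl group converts the C4–Si bond into C4–OH with retention and frees the C15 hydroxyl, while basic peroxide leaves the enol ether and the trisubstituted alkene alone.

Step 10
Reactants: 14 (2S,4R,4aS,6R,7R)-7-(hydroxymethyl)-4-methyl-2-(2-methylprop-1-en-1-yl)-3,4,4a,5,6,7-hexahydro-2H-chromen-6-ol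
Product: 15 [(2S,4R,4aS,6R,7R)-6-hydroxy-4-methyl-2-(2-methylprop-1-en-1-yl)-3,4,4a,5,6,7-hexahydro-2H-chromen-7-yl]methyl 4-methylbenzenesulfonate
Conditions: TsCl (1.1 equiv), Et3N, Me3N·HCl (cat.), CH2Cl2, 0 °C
Reagents that add atoms: 4-methylbenzenesulfonyl chloride, Cc1ccc(cc1)S(Cl)(=O)=O
Why: Sulfonylation is much faster at the primary C15 hydroxyl than at the axial secondary C4 hydroxyl, so selective mono-tosylation is expected under amine-buffered conditions that spare the enol ether.

Step 11
Reactants: 15 primary tosylate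
Product: 16 (2S,4R,4aS,6R,7S)-4,7-dimethyl-2-(2-methylprop-1-en-1-yl)-3,4,4a,5,6,7-hexahydro-2H-chromen-6-ol
Conditions: LiEt3BH (3 equiv), THF, 0 °C to rt
Reagents that add atoms: none
Why: SN2 displacement of the primary tosylate by lithium triethylborohydride turns C15 into the C3 methyl group, faster than 4-exo closure of the C4 alkoxide to an oxetane; enol ether and alkenes are inert.

Step 12
Reactants: 16 (2S,4R,4aS,6R,7S)-4,7-dimethyl-2-(2-methylprop-1-en-1-yl)-3,4,4a,5,6,7-hexahydro-2H-chromen-6-ol
Product: 17 (2S,4R,4aS,6R,7S)-4,7-dimethyl-2-(2-methylprop-1-en-1-yl)-3,4,4a,5,6,7-hexahydro-2H-chromen-6-yl acetate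
Conditions: Ac2O, pyridine, DMAP (cat.), CH2Cl2, rt
Reagents that add atoms: acetic anhydride, CC(=O)OC(C)=O
Why: DMAP-catalysed acetylation of the only free hydroxyl (axial C4–OH) while the C9 oxygen is still locked in the pyran ring gives the C4 acetate without any differentiation problem.

Step 13
Reactants: 17 (2S,4R,4aS,6R,7S)-4,7-dimethyl-2-(2-methylprop-1-en-1-yl)-3,4,4a,5,6,7-hexahydro-2H-chromen-6-yl acetate
Product: 19 (1R,2S,5S)-5-[(2R,4S)-4-hydroxy-6-methylhept-5-en-2-yl]-2-methyl-4-oxocyclohexyl acetate, via lactol 18 (not isolated)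
Conditions: PPTS (0.1 equiv), THF–H2O (4:1), 0 °C to rt
Reagents that add atoms: water, O
Why: Mild acid-catalysed hydration of the cyclic enol ether (C-protonation at C2, water capture of the oxocarbenium ion at C1, opening of the hemiketal) releases the C1 ketone and the C9 hydroxyl; at this low acidity neither ionisation of the allylic C9–O bond nor enolisation towards C6 should compete, and the C6 configuration set in step 8 is in any case the thermodynamically preferred one.

Step 14
Reactants: 19 (1R,2S,5S)-5-[(2R,4S)-4-hydroxy-6-methylhept-5-en-2-yl]-2-methyl-4-oxocyclohexyl acetate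
Product: 20 (1R,2S,5S)-5-[(2R,4R)-4-(acetyloxy)-6-methylhept-5-en-2-yl]-2-methyl-4-oxocyclohexyl acetate
Conditions: AcOH, PPh3, DIAD, PhMe, −20 to 0 °C
Reagents that add atoms: acetic acid, CC(=O)O
Why: Mitsunobu esterification: the C9 alcohol, activated as its alkoxyphosphonium ion, is displaced by acetate in an SN2 reaction, which inverts C9 from S to the R configuration of the target and installs the acetate in the same operation; the tertiary hydroxyl of the closed lactol form is too hindered to react.

Step 15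
Reactants: 20 (1R,2S,5S)-5-[(2R,4R)-4-(acetyloxy)-6-methylhept-5-en-2-yl]-2-methyl-4-oxocyclohexyl acetate
Product: 21 (1R,2S,4R,5S)-5-[(2R,4R)-4-(acetyloxy)-6-methylhept-5-en-2-yl]-4-hydroxy-2-methylcyclohexyl acetate
Conditions: NaBH4, CeCl3·7H2O, MeOH, −40 °C
Reagents that add atoms: none
Why: Luche-type borohydride reduction: the small hydride should attack the chair cyclohexanone axially (the face of the axial hydrogens on C3 and C5; the axial C4 acetate lies on the other face), giving the equatorial C1 alcohol trans to the C6 side chain, and the acetates survive at −40 °C.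

Step 16
Reactants: 21 (1R,2S,4R,5S)-5-[(2R,4R)-4-(acetyloxy)-6-methylhept-5-en-2-yl]-4-hydroxy-2-methylcyclohexyl acetate; 22 (2Z)-2-methylbut-2-enoic acid (angelic acid)
Product: 24 (1R,2S,4R,5S)-4-(acetyloxy)-2-[(2R,4R)-4-(acetyloxy)-6-methylhept-5-en-2-yl]-5-methylcyclohexyl (2Z)-2-methylbut-2-enoate, via mixed anhydride 23 (not isolated)
Conditions: 22, 2,4,6-Cl3C6H2COCl, Et3N, PhMe, rt; then 21, 80 °C
Reagents that add atoms: none
Why: Yamaguchi esterification through the mixed 2,4,6-trichlorobenzoic anhydride without a nucleophilic catalyst, conditions under which hindered secondary alcohols are acylated by angelic acid without Z-to-E isomerisation to the tiglate.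

**Compound list**

1 | (3R)-5-methoxy-3-methyl-5-oxopentanoic acid (methyl hydrogen (R)-3-methylglutarate) | COC(=O)C[C@H](C)CC(=O)O | starting material
2 | (2-methylprop-1-en-1-yl)magnesium bromide | CC(C)=C[Mg]Br | starting material
3 | methyl (3S)-5-chloro-3-methyl-5-oxopentanoate (acid chloride) | COC(=O)C[C@H](C)CC(=O)Cl | intermediate
4 | methyl (3R)-3,7-dimethyl-5-oxooct-6-enoate | COC(=O)C[C@H](C)CC(=O)C=C(C)C | intermediate
5 | methyl (3R,5S)-5-hydroxy-3,7-dimethyloct-6-enoate | COC(=O)C[C@H](C)C[C@H](O)C=C(C)C | intermediate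
6 | (4R,6S)-4-methyl-6-(2-methylprop-1-en-1-yl)oxan-2-one | O=C1C[C@H](C)C[C@@H](C=C(C)C)O1 | intermediate
7 | (2S,4R)-4-methyl-2-(2-methylprop-1-en-1-yl)-3,4-dihydro-2H-pyran-6-yl diphenyl phosphate | O=P(Oc1ccccc1)(Oc1ccccc1)OC1=C[C@H](C)C[C@@H](C=C(C)C)O1 | intermediate
8 | prop-2-yn-1-ol | C#CCO | starting material
9 | (2Z)-3-(tributylstannyl)prop-2-en-1-ol | CCCC[Sn](CCCC)(CCCC)/C=C\CO | intermediate
10 | (2Z)-3-[(2S,4R)-4-methyl-2-(2-methylprop-1-en-1-yl)-3,4-dihydro-2H-pyran-6-yl]prop-2-en-1-ol | OC/C=C\C1=C[C@H](C)C[C@@H](C=C(C)C)O1 | intermediate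
11 | chloro(ethenyl)dimethylsilane | C=C[Si](C)(C)Cl | starting material
12 | ethenyl(dimethyl){[(2Z)-3-[(2S,4R)-4-methyl-2-(2-methylprop-1-en-1-yl)-3,4-dihydro-2H-pyran-6-yl]prop-2-en-1-yl]oxy}silane | C=C[Si](C)(C)OC/C=C\C1=C[C@H](C)C[C@@H](C=C(C)C)O1 | intermediate
13 | silicon-tethered cycloadduct: (2S,4R,4aS,6R,7R)-4-methyl-2-(2-methylprop-1-en-1-yl)-3,4,4a,5,6,7-hexahydro-2H-chromene with C6–Si(CH3)2–O–CH2–C7 as a cis-fused 2,2-dimethyl-1,2-oxasilolane | O1C2=C[C@@H]3CO[Si](C)(C)[C@@H]3C[C@H]2[C@H](C)C[C@H]1C=C(C)C | intermediate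
14 | (2S,4R,4aS,6R,7R)-7-(hydroxymethyl)-4-methyl-2-(2-methylprop-1-en-1-yl)-3,4,4a,5,6,7-hexahydro-2H-chromen-6-ol | O1C2=C[C@H](CO)[C@H](O)C[C@H]2[C@H](C)C[C@H]1C=C(C)C | intermediate
15 | [(2S,4R,4aS,6R,7R)-6-hydroxy-4-methyl-2-(2-methylprop-1-en-1-yl)-3,4,4a,5,6,7-hexahydro-2H-chromen-7-yl]methyl 4-methylbenzenesulfonate | O1C2=C[C@H](COS(=O)(=O)c3ccc(C)cc3)[C@H](O)C[C@H]2[C@H](C)C[C@H]1C=C(C)C | intermediate
16 | (2S,4R,4aS,6R,7S)-4,7-dimethyl-2-(2-methylprop-1-en-1-yl)-3,4,4a,5,6,7-hexahydro-2H-chromen-6-ol | O1C2=C[C@H](C)[C@H](O)C[C@H]2[C@H](C)C[C@H]1C=C(C)C | intermediate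
17 | (2S,4R,4aS,6R,7S)-4,7-dimethyl-2-(2-methylprop-1-en-1-yl)-3,4,4a,5,6,7-hexahydro-2H-chromen-6-yl acetate | O1C2=C[C@H](C)[C@H](OC(C)=O)C[C@H]2[C@H](C)C[C@H]1C=C(C)C | intermediate
18 | lactol: (2S,4R,4aS,6R,7S)-8a-hydroxy-4,7-dimethyl-2-(2-methylprop-1-en-1-yl)octahydro-2H-chromen-6-yl acetate (both configurations at C8a) | O1C2(O)C[C@H](C)[C@H](OC(C)=O)C[C@H]2[C@H](C)C[C@H]1C=C(C)C | intermediate
19 | (1R,2S,5S)-5-[(2R,4S)-4-hydroxy-6-methylhept-5-en-2-yl]-2-methyl-4-oxocyclohexyl acetate | O=C1C[C@H](C)[C@H](OC(C)=O)C[C@H]1[C@H](C)C[C@@H](C=C(C)C)O | intermediate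
20 | (1R,2S,5S)-5-[(2R,4R)-4-(acetyloxy)-6-methylhept-5-en-2-yl]-2-methyl-4-oxocyclohexyl acetate | O=C1C[C@H](C)[C@H](OC(C)=O)C[C@H]1[C@H](C)C[C@H](C=C(C)C)OC(C)=O | intermediate
21 | (1R,2S,4R,5S)-5-[(2R,4R)-4-(acetyloxy)-6-methylhept-5-en-2-yl]-4-hydroxy-2-methylcyclohexyl acetate | O[C@@H]1C[C@H](C)[C@H](OC(C)=O)C[C@H]1[C@H](C)C[C@H](C=C(C)C)OC(C)=O | intermediate
22 | (2Z)-2-methylbut-2-enoic acid (angelic acid) | C/C=C(/C)C(=O)O | starting material
23 | (2Z)-2-methylbut-2-enoic 2,4,6-trichlorobenzoic anhydride | C/C=C(/C)C(=O)OC(=O)c1c(Cl)cc(Cl)cc1Cl | intermediate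
24 | (1R,2S,4R,5S)-4-(acetyloxy)-2-[(2R,4R)-4-(acetyloxy)-6-methylhept-5-en-2-yl]-5-methylcyclohexyl (2Z)-2-methylbut-2-enoate | C/C=C(/C)C(=O)O[C@@H]1C[C@H](C)[C@H](OC(C)=O)C[C@H]1[C@H](C)C[C@H](C=C(C)C)OC(C)=O | target

**Step count**

Total: 16 steps. Longest linear sequence: 15 steps (steps 1–4 and 6–16); step 5 is a one-step branch.

**Steps most likely to fail, with fallbacks**

Step 8. The unactivated vinylsilane may add too slowly within the usable thermal window. Prolonged heating would then allow [1,5]-hydrogen shift in the (Z)-dienyl ether, Claisen ring expansion of the allyl vinyl ether in the product, or acid-induced spiroketalisation, and the π-facial selectivity may be incomplete. The fallback sets out from dienol 10 and replaces the silicon tether by a boron tether with a more electron-poor dienophile. Transesterification of 10 with dibutyl ethenylboronate (PhMe, 40 °C, butanol removed under reduced pressure) should give butyl {(2Z)-3-[(2S,4R)-4-methyl-2-(2-methylprop-1-en-1-yl)-3,4-dihydro-2H-pyran-6-yl]prop-2-en-1-yl} ethenylboronate F1. Its alkenylboronate-tethered intramolecular Diels–Alder reaction, expected at about 110–130 °C because the vacant boron p orbital lowers the dienophile LUMO, should give the cis-fused 2-butoxy-1,2-oxaborolane cycloadduct F2 under the same geometric control. Oxidation of the C–B bond with retention (NaBO3·4H2O, THF–H2O) returns to the route at diol 14.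

Step 14. The activated allylic alcohol may ionise to a prenyl-type cation instead of undergoing SN2 displacement, which would lead to SN2′ capture at C11, loss of configuration at C9 or elimination to a diene. The fallback sets out from hydroxy ketone 19 and sets C9 by reagent-controlled reduction instead of inversion. Reduction of the C1 ketone (NaBH4, CeCl3, MeOH, −40 °C) should give (1R,2S,4R,5S)-4-hydroxy-5-[(2R,4S)-4-hydroxy-6-methylhept-5-en-2-yl]-2-methylcyclohexyl acetate F3. MnO2 (CH2Cl2) oxidises only the allylic alcohol, to (1R,2S,4R,5S)-4-hydroxy-2-methyl-5-[(2R)-6-methyl-4-oxohept-5-en-2-yl]cyclohexyl acetate F4. Yamaguchi acylation with 22 as in step 16 gives (1R,2S,4R,5S)-4-(acetyloxy)-5-methyl-2-[(2R)-6-methyl-4-oxohept-5-en-2-yl]cyclohexyl (2Z)-2-methylbut-2-enoate F5. Corey–Bakshi–Shibata reduction with the (S)-catalyst and catecholborane at −78 °C then gives (1R,2S,4R,5S)-4-(acetyloxy)-2-[(2R,4R)-4-hydroxy-6-methylhept-5-en-2-yl]-5-methylcyclohexyl (2Z)-2-methylbut-2-enoate F6. Acetylation (Ac2O, pyridine, DMAP) comes back to the route at the target 24.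

Step 15. The branched equatorial substituent on C6 may erode the preference for axial hydride attack, so that equatorial attack delivers a substantial share of the axial C1 alcohol. The fallback sets out from ketone 20 and makes the opposite selectivity the productive one. L-Selectride (THF, −78 °C) attacks equatorially and should give the axial alcohol (1R,2S,4S,5S)-5-[(2R,4R)-4-(acetyloxy)-6-methylhept-5-en-2-yl]-4-hydroxy-2-methylcyclohexyl acetate F7. Mitsunobu esterification with angelic acid 22 (PPh3, DIAD, PhMe, 0 °C to rt) inverts C1 and comes back to the route at the target 24.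

**Further compounds**

F1 | step 8 | butyl {(2Z)-3-[(2S,4R)-4-methyl-2-(2-methylprop-1-en-1-yl)-3,4-dihydro-2H-pyran-6-yl]prop-2-en-1-yl} ethenylboronate | C=CB(OCCCC)OC/C=C\C1=C[C@H](C)C[C@@H](C=C(C)C)O1
F2 | step 8 | boron-tethered cycloadduct: analogue of 13 with a cis-fused 2-butoxy-1,2-oxaborolane in place of the oxasilolane | O1C2=C[C@@H]3COB(OCCCC)[C@@H]3C[C@H]2[C@H](C)C[C@H]1C=C(C)C
F3 | step 14 | (1R,2S,4R,5S)-4-hydroxy-5-[(2R,4S)-4-hydroxy-6-methylhept-5-en-2-yl]-2-methylcyclohexyl acetate | O[C@@H]1C[C@H](C)[C@H](OC(C)=O)C[C@H]1[C@H](C)C[C@@H](C=C(C)C)O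
F4 | step 14 | (1R,2S,4R,5S)-4-hydroxy-2-methyl-5-[(2R)-6-methyl-4-oxohept-5-en-2-yl]cyclohexyl acetate | O[C@@H]1C[C@H](C)[C@H](OC(C)=O)C[C@H]1[C@H](C)CC(=O)C=C(C)C
F5 | step 14 | (1R,2S,4R,5S)-4-(acetyloxy)-5-methyl-2-[(2R)-6-methyl-4-oxohept-5-en-2-yl]cyclohexyl (2Z)-2-methylbut-2-enoate | C/C=C(/C)C(=O)O[C@@H]1C[C@H](C)[C@H](OC(C)=O)C[C@H]1[C@H](C)CC(=O)C=C(C)C
F6 | step 14 | (1R,2S,4R,5S)-4-(acetyloxy)-2-[(2R,4R)-4-hydroxy-6-methylhept-5-en-2-yl]-5-methylcyclohexyl (2Z)-2-methylbut-2-enoate | C/C=C(/C)C(=O)O[C@@H]1C[C@H](C)[C@H](OC(C)=O)C[C@H]1[C@H](C)C[C@H](C=C(C)C)O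
F7 | step 15 | (1R,2S,4S,5S)-5-[(2R,4R)-4-(acetyloxy)-6-methylhept-5-en-2-yl]-4-hydroxy-2-methylcyclohexyl acetate | O[C@H]1C[C@H](C)[C@H](OC(C)=O)C[C@H]1[C@H](C)C[C@H](C=C(C)C)OC(C)=O
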